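Ring B of the target is a masked 2,6-dimethyl-1,4-benzoquinone: its oxygens sit para at C6 and C9, and its methyls on C8 and C10 flank C9. Ring A, with the gem-dimethyl carbon C4 next to the ring-fusion carbon C5, is a masked 4-methylpenta-1,3-diene. A catalytic enantioselective Diels–Alder reaction between these two flat, achiral, commercial compounds therefore closes ring A by forming C4–C5 together with C1–C10 and sets the quaternary C10 in the first step. The later steps saturate the adduct, add C11 to C9, correct C5, reduce C6 and build the spiro ether–lactone at C13 by a carbonylative double cyclisation.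

Key step: step 1

Assumption: labdane numbering is used throughout (ring A = C1–C5 and C10, ring B = C5–C10, C17 on C8, C18 and C19 on C4, C20 on C10, side chain C11–C16). The antipodes named for the two chiral catalysts (steps 1 and 6) follow the usual facial models of these catalyst classes, and the mirror-image catalyst would be taken if the sense of induction proved opposite.

Step 1
Reactants: 1 2,6-dimethyl-1,4-benzoquinone; 2 4-methylpenta-1,3-diene
Product: 3 (4aR,8aS)-2,5,5,8a-tetramethyl-4a,5,8,8a-tetrahydronaphthalene-1,4-dione (cis-fused adduct)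
Conditions: (R)-3,3-diphenyl-1-(2-methylphenyl)tetrahydro-1H,3H-pyrrolo[1,2-c][1,3,2]oxazaborole (20 mol%), HN(SO2CF3)2 (20 mol%), CH2Cl2, −78 to −20 °C, diene in threefold excess
Reagents that add atoms: none
Why: The protonated oxazaborolidine binds the C6 carbonyl of 1 (the only one flanked by C–H; the C9 carbonyl is screened by two methyls), which makes C10 the β-carbon, so the unsubstituted diene terminus C1 bonds to C10 and the gem-dimethyl terminus C4 to the α-carbon C5 in an asynchronous Lewis-acid-catalysed Diels–Alder reaction, the closest known reaction type being the catalytic enantioselective quinone Diels–Alder reaction. Ring A closes by intermolecular [4+2] cycloaddition, suprafacial on both partners, the C4–C5 bond completing the six-membered ring behind the leading C1–C10 bond, and because the step is a pure addition every atom of 1 and 2 is kept in 3. C10 is set by the catalyst, which shields one face of the bound C5=C10 bond, and C5 arises cis (H-5 syn to the angular methyl) by suprafacial addition and is corrected in step 4. Regioselectivity is secured by the site of Lewis-acid binding and by sterics (the other orientation would join two quaternary carbons), and mono-addition by the lower reactivity of the ene-dione product. The diene has no stereogenic terminus, so no endo/exo question arises; its reluctant s-cis conformer is the risk, offset by the strong activation of the quinone.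

Step 2
Reactants: 3
Product: 4 (2R,4aR,8aS)-2,5,5,8a-tetramethyloctahydronaphthalene-1,4-dione (cis-fused, 8α-methyl)
Conditions: H2 (1 atm), 10% Pd/C, EtOAc, rt
Reagents that add atoms: none
Why: Heterogeneous catalytic hydrogenation saturates the ring A alkene and the electron-poor C7=C8 bond of the ene-dione, hydrogen arriving on the convex face of the cis-fused bicycle (the face of the angular methyl and H-5, the concave face being covered by ring A), which sets C8 with H β and methyl α, and the neutral medium leaves this epimerisable centre untouched.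

Step 3
Reactants: 4
Product: 7 (1R,2R,4aR,8aS)-2,5,5,8a-tetramethyloctahydrospiro[naphthalene-1,2'-oxiran]-4-one (cis-fused 9α,11-epoxy 6-ketone), via lithium C6-enolate 5 (not isolated), via chlorohydrin alkoxide 6 (not isolated)
Conditions: LiN(i-Pr)2 (1.05 equiv), THF, −78 °C; then ICH2Cl (1.5 equiv), n-BuLi (1.5 equiv), −78 °C to rt; aq. NH4Cl
Reagents that add atoms: chloroiodomethane ClCI
Why: Kinetic deprotonation at C7 masks the less hindered C6 ketone as its lithium enolate (in situ enolate protection), so that chloromethyllithium adds only to the C9 ketone, from the convex β face because the α face is blocked by ring A and the 8α-methyl, and the chlorohydrin alkoxide closes by intramolecular Williamson displacement to the epoxide with C11 β and oxygen α (lithium carbenoid epoxidation of a ketone).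

Step 4
Reactants: 7
Product: 9 (1R,2R,4R,4aS,8aS)-2,5,5,8a-tetramethyloctahydrospiro[naphthalene-1,2'-oxiran]-4-ol (trans-fused 9α,11-epoxy 6β-alcohol), via trans-fused ketone 8 (not isolated)
Conditions: NaOMe (0.2 equiv), MeOH, 40 °C; then NaBH4, 0 °C
Reagents that add atoms: none
Why: Methoxide equilibrates C5 through the C6 enolate to the trans-fused ketone, favoured because in the cis isomer the axial C4 group clashes with the axial oxygen on C9, and sodium borohydride then attacks C6 from the open α face (the β face is screened by the axial C10 and C4 methyls) to give the axial 6β alcohol (base epimerisation followed by diastereoselective ketone reduction).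

Step 5
Reactants: 9 trans-fused epoxy alcohol; 10 2-methylprop-2-en-1-ol
Product: 12 (1R,2R,4R,4aS,8aS)-1-(4-hydroxy-3-methylidenebutyl)-2,5,5,8a-tetramethyldecahydronaphthalene-1,4-diol, via dilithiated methallyl alcohol 11 (not isolated)
Conditions: 10 (4 equiv), n-BuLi (8.5 equiv), TMEDA, Et2O, 0 °C to rt; then 9, THF, 0 to 40 °C; aq. NH4Cl
Reagents that add atoms: none
Why: The allyl anion of dilithiated methallyl alcohol opens the spiro-epoxide by SN2 attack at its unsubstituted carbon C11, which forms the C11–C12 bond, frees the tertiary 9α-alkoxide without touching C9 and delivers the 2-methylene-1,5-diol array (epoxide opening by an allyllithium).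

Step 6
Reactants: 12
Product: 13 (5S,6R,8R,9R,10S,13S)-6-hydroxy-9,13-epoxylabdane lactone in which C15 is the carbonyl carbon while C16 carries the ring oxygen
Conditions: Pd(OCOCF3)2 (10 mol%), (S,S)-Bn-BOXAX [(S)-2,2'-bis((4S)-4-benzyl-4,5-dihydrooxazol-2-yl)-1,1'-binaphthyl] (20 mol%), p-benzoquinone (3 equiv), CO (1 atm), CH2Cl2, rt
Reagents that add atoms: carbon monoxide [C-]#[O+]
Why: Divalent palladium bound to the chiral bis-oxazoline activates the 1,1-disubstituted alkene for 5-exo-trig attack by the tertiary 9α-hydroxyl at C13 (Wacker-type oxypalladation), the resulting alkylpalladium has no β-hydrogen and inserts CO, and the acylpalladium is captured by the C16 hydroxyl to close the γ-lactone, the ligand choosing the alkene face and hence the C13 configuration while p-benzoquinone reoxidises zerovalent palladium (enantioselective oxypalladation–carbonylation–lactonisation cascade).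

Step 7
Reactants: 13
Product: 14 target
Conditions: Ac2O (5 equiv), DMAP (0.2 equiv), pyridine, 40 °C
Reagents that add atoms: acetic anhydride CC(=O)OC(C)=O
Why: Nucleophile-catalysed acylation esterifies the only remaining hydroxyl, the hindered axial 6β-alcohol, with retention at C6 and without strong base, so the base-sensitive β-alkoxy lactone is not opened (DMAP-catalysed acetylation).

Compound list
1 | 2,6-dimethyl-1,4-benzoquinone | CC1=CC(=O)C=C(C)C1=O | starting material
2 | 4-methylpenta-1,3-diene | CC(C)=CC=C | starting material
3 | (4aR,8aS)-2,5,5,8a-tetramethyl-4a,5,8,8a-tetrahydronaphthalene-1,4-dione (cis-fused; 10β-methyl, 5β-H) | O=C1C=C(C)C(=O)[C@@]2(C)CC=CC(C)(C)[C@@H]12 | intermediate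
4 | (2R,4aR,8aS)-2,5,5,8a-tetramethyloctahydronaphthalene-1,4-dione (cis-fused; 8α-methyl) | O=C1C[C@@H](C)C(=O)[C@@]2(C)CCCC(C)(C)[C@@H]12 | intermediate
5 | lithium C6-enolate of 4 (C6=C7) | [Li]OC1=C[C@@H](C)C(=O)[C@@]2(C)CCCC(C)(C)[C@@H]12 | intermediate
6 | dilithium chlorohydrin alkoxide (9α-OLi, 9β-CH2Cl, C6 enolate) | [Li]OC1=C[C@@H](C)[C@](O[Li])(CCl)[C@@]2(C)CCCC(C)(C)[C@@H]12 | intermediate
7 | (1R,2R,4aR,8aS)-2,5,5,8a-tetramethyloctahydrospiro[naphthalene-1,2'-oxiran]-4-one (cis-fused; epoxide O α, CH2 β) | O=C1C[C@@H](C)[C@]3(CO3)[C@@]2(C)CCCC(C)(C)[C@@H]12 | intermediate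
8 | (1R,2R,4aS,8aS)-2,5,5,8a-tetramethyloctahydrospiro[naphthalene-1,2'-oxiran]-4-one (trans-fused) | O=C1C[C@@H](C)[C@]3(CO3)[C@@]2(C)CCCC(C)(C)[C@H]12 | intermediate
9 | (1R,2R,4R,4aS,8aS)-2,5,5,8a-tetramethyloctahydrospiro[naphthalene-1,2'-oxiran]-4-ol (6β-OH) | O[C@@H]1C[C@@H](C)[C@]3(CO3)[C@@]2(C)CCCC(C)(C)[C@H]12 | intermediate
10 | 2-methylprop-2-en-1-ol (methallyl alcohol) | CC(=C)CO | starting material
11 | dilithiated 2-methylprop-2-en-1-ol | [Li]CC(=C)CO[Li] | intermediate
12 | (1R,2R,4R,4aS,8aS)-1-(4-hydroxy-3-methylidenebutyl)-2,5,5,8a-tetramethyldecahydronaphthalene-1,4-diol (15-norlabd-13(14)-ene-6β,9α,16-triol) | O[C@@H]1C[C@@H](C)[C@](O)(CCC(=C)CO)[C@@]2(C)CCCC(C)(C)[C@H]12 | intermediate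
13 | (5S,6R,8R,9R,10S,13S)-6-hydroxy-9,13-epoxylabdane lactone (C15 carbonyl, O on C16) | O[C@@H]1C[C@@H](C)[C@]2(CC[C@]3(COC(=O)C3)O2)[C@@]2(C)CCCC(C)(C)[C@H]12 | intermediate
14 | (5S,6R,8R,9R,10S,13S)-6-acetoxy-9,13-epoxylabdane lactone (C15 carbonyl, O on C16) | CC(=O)O[C@@H]1C[C@@H](C)[C@]2(CC[C@]3(COC(=O)C3)O2)[C@@]2(C)CCCC(C)(C)[C@H]12 | target

Total step count: 7
Longest linear sequence: 7 steps (from 1 to 14)

Steps most likely to fail

The first risk lies in step 1, the cycloaddition. The (Z)-methyl of the diene disfavours the s-cis conformer, so the cycloaddition may be slow at the methyl-bearing β-carbon and lose out to stepwise [2+2] or ene pathways. The diene may also oligomerise, or isomerise under the acid to 2-methylpenta-1,3-diene, which would add faster and give a regioisomeric ring A. The fallback sets out from 1 and uses a far more nucleophilic 2-silyloxy diene, 4-methyl-2-[tri(propan-2-yl)silyloxy]penta-1,3-diene F1 (from mesityl oxide, i-Pr3SiOSO2CF3 and Et3N). Under the same oxazaborolidinium catalysis its CH2 terminus should add to C10 in a Mukaiyama–Michael step and the enolate should then close onto C4, giving the silyl enol ether adduct F2 with the same C1–C10 and C4–C5 bonds. CsF and PhN(SO2CF3)2 would convert F2 into the enol triflate F3, and Pd(OAc)2, PPh3, HCO2H and Bu3N would reduce the triflate to the C2=C3 alkene. The fallback comes back to the route at 3.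

The second risk lies in step 6, the carbonylative double cyclisation. Ligand control over the alkene face may be insufficient, since the two faces of the 1,1-disubstituted alkene differ little as seen from the decalin, which would give both C13 epimers. Oxidation of the allylic alcohol by divalent palladium may also outpace cyclisation by the hindered tertiary hydroxyl. The fallback sets out from 9 and fixes C13 by a stereospecific epoxide opening. The epoxide of 9 would be opened with dilithiated 3-methylbut-3-en-1-ol (n-BuLi, TMEDA) to give the homoallylic triol F4. A vanadium-catalysed asymmetric epoxidation directed by the primary homoallylic hydroxyl (VO(Oi-Pr)3, chiral bis-hydroxamic acid ligand, cumene hydroperoxide, toluene) would give the 13,16-epoxide F5, with the ligand antipode chosen for the configuration shown. Camphorsulfonic acid in CH2Cl2 would let the 9α-hydroxyl open the epoxide at the tertiary C13 with inversion (5-exo), giving the spiro ether diol F6. TEMPO with PhI(OAc)2 would oxidise the less hindered C15 alcohol and lactonise onto the neopentyl C16 hydroxyl. The fallback comes back to the route at 13.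

The third risk lies in step 3, the methylene transfer to C9. Enolate masking may be incomplete, so that the carbenoid attacks C6, or the short-lived carbenoid may decompose before it adds to the hindered C9 carbonyl. The fallback sets out from 4 and replaces the in situ enolate and the lithium carbenoid by an isolated silyl enol ether and a sulfur ylide. LiN(i-Pr)2 and Me3SiCl at −78 °C would give the C6 trimethylsilyl enol ether F7. Dimethylsulfonium methylide (Me3S+ I−, KN(SiMe3)2, THF) would transfer methylene to the C9 ketone from the convex face (Corey–Chaykovsky reaction) to give the epoxy silyl enol ether F8. K2CO3 in MeOH would cleave the enol ether. The fallback comes back to the route at 7.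

Further compounds
F1 | step 1 | 4-methyl-2-[tri(propan-2-yl)silyloxy]penta-1,3-diene | C=C(O[Si](C(C)C)(C(C)C)C(C)C)C=C(C)C
F2 | step 1 | (4aR,8aS)-2,5,5,8a-tetramethyl-7-[tri(propan-2-yl)silyloxy]-4a,5,8,8a-tetrahydronaphthalene-1,4-dione | O=C1C=C(C)C(=O)[C@@]2(C)CC(O[Si](C(C)C)(C(C)C)C(C)C)=CC(C)(C)[C@@H]12
F3 | step 1 | enol triflate corresponding to F2 (OSO2CF3 on C2 of ring A) | O=C1C=C(C)C(=O)[C@@]2(C)CC(OS(=O)(=O)C(F)(F)F)=CC(C)(C)[C@@H]12
F4 | step 6 | (1R,2R,4R,4aS,8aS)-1-(5-hydroxy-3-methylidenepentyl)-2,5,5,8a-tetramethyldecahydronaphthalene-1,4-diol | O[C@@H]1C[C@@H](C)[C@](O)(CCC(=C)CCO)[C@@]2(C)CCCC(C)(C)[C@H]12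
F5 | step 6 | 13,16-epoxide of F4 | O[C@@H]1C[C@@H](C)[C@](O)(CC[C@@]3(CCO)CO3)[C@@]2(C)CCCC(C)(C)[C@H]12
F6 | step 6 | (13S)-9,13-epoxylabdane-6β,15,16-triol | O[C@@H]1C[C@@H](C)[C@]2(CC[C@](CCO)(CO)O2)[C@@]2(C)CCCC(C)(C)[C@H]12
F7 | step 3 | C6 trimethylsilyl enol ether of 4 | C[Si](C)(C)OC1=C[C@@H](C)C(=O)[C@@]2(C)CCCC(C)(C)[C@@H]12
F8 | step 3 | C6 trimethylsilyl enol ether of 7 | C[Si](C)(C)OC1=C[C@@H](C)[C@]3(CO3)[C@@]2(C)CCCC(C)(C)[C@@H]12
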